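The dihydropyranone ring (pyranone numbering) is cut into two three-atom pieces. O1–C2–C3 is diethylphosphonoacetic acid, an O,C-bis-nucleophile, and C4–C5–C6 is a trans-2,3-epoxy aldehyde, a bis-electrophile. The plan exploits that ring carbon C6 is at once the lactone carbinol carbon, allylic to the C1'=C2' alkene and vicinal to oxygenated C5. In one operation the carboxylate opens the vinyl oxirane at C6 with inversion. The resulting ester then closes the ring by intramolecular Horner–Wadsworth–Emmons olefination of the C4 formyl group, which fixes the Z-alkene and frees only the C5 hydroxyl. Mitsunobu esterification with tiglic acid then inverts C5. The precursor is an acyclic epoxy aldehyde carrying the L-fucal-derived diacetate side chain.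

Key step: step 5

Numbering used below: lactone O1, C2 (C=O), C3=C4, C5, C6; side chain C1'=C2', C3', C4', C5'.
Assumption: the sense of induction in step 4 is assigned from the steric-shielding model of diarylprolinol silyl ethers (attack on the E, s-trans iminium ion anti to the CAr2(OSiMe3) group); both catalyst enantiomers are commercial.

Step 1
Reactants: 1 3,4-di-O-acetyl-L-fucal
Product: 2 (2E,4S,5S)-4-acetoxy-5-hydroxyhex-2-enal
Conditions: HgSO4 (2 mol %), 5 mM aq H2SO4, 1,4-dioxane, rt
Reagents that add atoms: water, SMILES O
Why: Mercury-catalysed hydration of the enol ether with allylic loss of the C3 acetate (Perlin-type glycal hydrolysis) should open the ring to the E-enal, and the two stereocentres that become C3' and C4' are carried over untouched from the sugar.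

Step 2
Reactants: 2 (2E,4S,5S)-4-acetoxy-5-hydroxyhex-2-enal
Product: 3 (2E,4S,5S)-4,5-diacetoxyhex-2-enal
Conditions: Ac2O, pyridine, CH2Cl2, 0 °C to rt
Reagents that add atoms: acetic anhydride, SMILES CC(=O)OC(C)=O
Why: Standard O-acetylation of the free secondary alcohol under weakly basic conditions, in which no stereocentre is touched.

Step 3
Reactants: 3 (2E,4S,5S)-4,5-diacetoxyhex-2-enal; 4 (triphenylphosphoranylidene)acetaldehyde
Product: 5 (2E,4E,6S,7S)-6,7-diacetoxyocta-2,4-dienal
Conditions: 4 (1.05 equiv), toluene, 70 °C
Reagents that add atoms: none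
Why: Wittig olefination with the formyl-stabilised ylide is E-selective and mild enough for the acetates, and near-stoichiometric ylide limits a second homologation.

Step 4
Reactants: 5 (2E,4E,6S,7S)-6,7-diacetoxyocta-2,4-dienal
Product: 6 (2S,3R)-3-[(1E,3S,4S)-3,4-diacetoxypent-1-en-1-yl]oxirane-2-carbaldehyde
Conditions: (S)-2-{bis[3,5-bis(trifluoromethyl)phenyl](trimethylsilyloxy)methyl}pyrrolidine (10 mol %), 35% aq H2O2, CH2Cl2, rt; short silica plug, used at once
Reagents that add atoms: hydrogen peroxide, SMILES OO
Why: In this iminium–enamine organocatalytic (Weitz–Scheffer-type) epoxidation, hydroperoxide adds to the β-carbon of the E-iminium ion anti to the bulky catalyst arm and the enamine closes the trans-oxirane on the same face, which sets (2S,3R) under catalyst control.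

Step 5
Reactants: 6 (2S,3R)-3-[(1E,3S,4S)-3,4-diacetoxypent-1-en-1-yl]oxirane-2-carbaldehyde; 7 diethylphosphonoacetic acid
Product: 9 (5R,6S)-6-[(1E,3S,4S)-3,4-diacetoxypent-1-en-1-yl]-5-hydroxy-5,6-dihydro-2H-pyran-2-one, via phosphonoacetate ester 8 (not isolated)
Conditions: 7 (1.1 equiv), iPr2NEt (1.1 equiv), LiOSO2CF3 (3 equiv), MeCN (0.3 M), 0 to 35 °C
Reagents that add atoms: none
Why: Proposed new method: with one equivalent of base only the carboxylate of 7 is formed (its CH2 is not acidic enough for iPr2NEt/LiOSO2CF3), and it opens the lithium-activated oxirane of 6 by SN2 attack at C6 to give 8, whose ester CH2 is now acidic, so that the base equivalent released by ring opening generates the phosphonate carbanion, which adds to the C4 formyl group and expels diethyl phosphate. The closest known reaction types are the lithium-salt-assisted and carboxylate openings of vinyl oxiranes and 2,3-epoxy alcohols at the allylic carbon and the intramolecular Horner–Wadsworth–Emmons lactone closure under Masamune–Roush conditions, and their merger on an epoxy aldehyde is the new element. The dihydropyranone ring closes in the C3–C4 step, a 6-exo-trig carbanion addition followed by syn elimination through the oxaphosphetane, and the six-membered ring allows only the Z alkene. C6 is set by stereospecific inversion of the (3R)-oxirane carbon, and C5 keeps its C–O bond and thus its configuration, which should give the 5,6-trans hydroxy lactone. The step needs attack at C6 rather than at C5 or C2': C6 is allylic and stabilises the loosened C–O bond, C5 is deactivated by the adjacent lithium-bound formyl group, and C2' is shielded by the acetoxy-bearing C3'. A halide-free lithium salt excludes halohydrin formation and double inversion, and because the single base equivalent ends as diethyl phosphate the medium finishes neutral, which should protect the acetates and suppress acyl migration, translactonisation and elimination.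

Step 6
Reactants: 9 (5R,6S)-6-[(1E,3S,4S)-3,4-diacetoxypent-1-en-1-yl]-5-hydroxy-5,6-dihydro-2H-pyran-2-one; 10 tiglic acid
Product: 11 (5S,6S)-6-[(1E,3S,4S)-3,4-diacetoxypent-1-en-1-yl]-5-[(E)-2-methylbut-2-enoyloxy]-5,6-dihydro-2H-pyran-2-one (target)
Conditions: PPh3, DIAD, toluene, -10 °C to rt
Reagents that add atoms: none
Why: In this Mitsunobu esterification tiglate displaces the allylic C5 alkoxyphosphonium group by SN2 with inversion to give the 5,6-cis ester, while anti elimination is disfavoured because H6 and the leaving group are syn in the trans-lactone and SN2' attack at the electron-poor C3 is mismatched.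

Compound list
1 | 3,4-di-O-acetyl-L-fucal | C[C@@H]1OC=C[C@H](OC(C)=O)[C@@H]1OC(C)=O | starting material
2 | (2E,4S,5S)-4-acetoxy-5-hydroxyhex-2-enal | O=C/C=C/[C@H](OC(C)=O)[C@H](C)O | intermediate
3 | (2E,4S,5S)-4,5-diacetoxyhex-2-enal | O=C/C=C/[C@H](OC(C)=O)[C@H](C)OC(C)=O | intermediate
4 | (triphenylphosphoranylidene)acetaldehyde | O=CC=P(c1ccccc1)(c1ccccc1)c1ccccc1 | starting material
5 | (2E,4E,6S,7S)-6,7-diacetoxyocta-2,4-dienal | O=C/C=C/C=C/[C@H](OC(C)=O)[C@H](C)OC(C)=O | intermediate
6 | (2S,3R)-3-[(1E,3S,4S)-3,4-diacetoxypent-1-en-1-yl]oxirane-2-carbaldehyde | O=C[C@H]1O[C@@H]1/C=C/[C@H](OC(C)=O)[C@H](C)OC(C)=O | intermediate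
7 | diethylphosphonoacetic acid | OC(=O)CP(=O)(OCC)OCC | starting material
8 | (2S,3S,4E,6S,7S)-6,7-diacetoxy-2-hydroxy-1-oxooct-4-en-3-yl 2-(diethoxyphosphoryl)acetate | O=C[C@@H](O)[C@@H](OC(=O)CP(=O)(OCC)OCC)/C=C/[C@H](OC(C)=O)[C@H](C)OC(C)=O | intermediate
9 | (5R,6S)-6-[(1E,3S,4S)-3,4-diacetoxypent-1-en-1-yl]-5-hydroxy-5,6-dihydro-2H-pyran-2-one | O[C@@H]1C=CC(=O)O[C@H]1/C=C/[C@H](OC(C)=O)[C@H](C)OC(C)=O | intermediate
10 | tiglic acid, (E)-2-methylbut-2-enoic acid | C/C=C(\C)C(=O)O | starting material
11 | (5S,6S)-6-[(1E,3S,4S)-3,4-diacetoxypent-1-en-1-yl]-5-[(E)-2-methylbut-2-enoyloxy]-5,6-dihydro-2H-pyran-2-one | C/C=C(\C)C(=O)O[C@H]1C=CC(=O)O[C@H]1/C=C/[C@H](OC(C)=O)[C@H](C)OC(C)=O | target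

Total step count: 6. Longest linear sequence: 6 steps (1 to 11).

Steps most likely to fail

1. Step 5 (Proposed new method).
- What may go wrong: the intermolecular opening of the oxirane may be too slow. The carboxylate may attack C5 or C2'. The acyl group may migrate from O6 to O5 before the olefination and lead to five-ring closure. The carboxylate may also be lost again by β-elimination from the hydroxy aldehyde.
- Fallback (known chemistry): it sets out from 6 and comes back at 9. A Z-selective Horner–Wadsworth–Emmons olefination of 6 with tert-butyl 2-(diphenoxyphosphoryl)acetate (NaH, THF, -78 °C) should give tert-butyl (2Z)-3-{(2R,3R)-3-[(1E,3S,4S)-3,4-diacetoxypent-1-en-1-yl]oxiran-2-yl}prop-2-enoate F1. BF3·OEt2 in CH2Cl2 at -78 to -30 °C then lets the ester carbonyl oxygen open the vinyl oxirane at the allylic C6 in the 6-endo mode, with inversion and loss of the tert-butyl group. This gives 9.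

2. Step 4.
- What may go wrong: the peroxide may add at the δ-carbon of the dienal iminium ion instead of the β-carbon. The facial selectivity may be poor. The amine catalyst may open the vinyl oxirane once it has formed.
- Fallback: it sets out from 5 and comes back at 6. A 1,2-reduction (NaBH4, CeCl3·7H2O, MeOH, -20 °C) should give (2E,4E,6S,7S)-6,7-diacetoxyocta-2,4-dien-1-ol F2. Sharpless asymmetric epoxidation (Ti(OiPr)4, D-(-)-diethyl tartrate, tBuOOH, 4 Å molecular sieves, CH2Cl2, -20 °C) is directed to the allylic-alcohol alkene and should give {(2R,3R)-3-[(1E,3S,4S)-3,4-diacetoxypent-1-en-1-yl]oxiran-2-yl}methanol F3. Oxidation with Dess–Martin periodinane (NaHCO3, CH2Cl2, 0 °C) then gives 6.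

3. Step 6.
- What may go wrong: elimination across C5–C6 to the 2-pyranone may occur, either from the activated alcohol or from the product under the basic betaine. Acyl transfer with retention through an acyloxyphosphonium species is also possible.
- Fallback: it sets out from 9 and comes back at 11, and it separates activation from displacement so that no basic betaine or hydrazide anion is present. Sulfonylation of 9 (ClCH2SO2Cl, pyridine, CH2Cl2, -20 °C) should give (5R,6S)-6-[(1E,3S,4S)-3,4-diacetoxypent-1-en-1-yl]-2-oxo-5,6-dihydro-2H-pyran-5-yl chloromethanesulfonate F4. This is displaced with inversion by caesium tiglate (from Cs2CO3 and 10, 18-crown-6, toluene, rt) to give 11.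

Further compounds
F1 | step 5 | tert-butyl (2Z)-3-{(2R,3R)-3-[(1E,3S,4S)-3,4-diacetoxypent-1-en-1-yl]oxiran-2-yl}prop-2-enoate | CC(C)(C)OC(=O)/C=C\[C@H]1O[C@@H]1/C=C/[C@H](OC(C)=O)[C@H](C)OC(C)=O
F2 | step 4 | (2E,4E,6S,7S)-6,7-diacetoxyocta-2,4-dien-1-ol | OC/C=C/C=C/[C@H](OC(C)=O)[C@H](C)OC(C)=O
F3 | step 4 | {(2R,3R)-3-[(1E,3S,4S)-3,4-diacetoxypent-1-en-1-yl]oxiran-2-yl}methanol | OC[C@H]1O[C@@H]1/C=C/[C@H](OC(C)=O)[C@H](C)OC(C)=O
F4 | step 6 | (5R,6S)-6-[(1E,3S,4S)-3,4-diacetoxypent-1-en-1-yl]-2-oxo-5,6-dihydro-2H-pyran-5-yl chloromethanesulfonate | ClCS(=O)(=O)O[C@@H]1C=CC(=O)O[C@H]1/C=C/[C@H](OC(C)=O)[C@H](C)OC(C)=O
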